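## Retrosynthetic overview

- Numbering (furo[3,4-c]furan): ring A = C1(aryl)–O2–C3–C3a(OH)–C6a; ring B = C3a–C4(aryl)–O5–C6–C6a.
- Enabling feature: in ring B the triad C4(H)(aryl)–O5–C6H2 is bonded to the rest only through C3a and C6a, so it is a latent carbonyl ylide (veratraldehyde O-methylide). C3a (oxygenated, fully substituted) and C6a are the α- and β-carbons of a butenolide once ring A is taken to the lactone level (C3 as carbonyl), a captodative 2π partner with two different faces.
- Key disconnection: ring B by a [3+2] cycloaddition that forms C6–C6a and C4–C3a together, joining the two veratryl halves at the quaternary carbinol C3a and setting C3a, C6a and C4.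
- Ring A is made first, as an (S)-5-aryl-3-pivaloyloxy-butenolide (from veratraldehyde by asymmetric 2-(ethoxycarbonyl)allylation, oxidative cleavage and enol acylation); its C1 aryl centre steers the cycloaddition and is then erased and reset.
- End game: lactone reduction opens ring A, benzylic oxidation gives the C1 hemiketal (ring A closed again), and hydride delivery to the convex face sets the endo C1 aryl group.

Key step: step 5

Remark: the target SMILES is read as the (1R,3aS,4S,6aR) isomer, cis-fused, with both aryl groups on the concave (endo) face, anti to the bridgehead OH and H; the route is laid out for this isomer.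

## Route

Step 1
Reactants: 1 3,4-dimethoxybenzaldehyde (veratraldehyde); 2 ethyl 2-(bromomethyl)acrylate
Product: 5 (S)-5-(3,4-dimethoxyphenyl)-3-methylenedihydrofuran-2(3H)-one, via silyl ether 3 (not isolated), via hydroxy ester 4 (not isolated)
Conditions: CrCl2 (10 mol %), chiral tridentate carbazole bis(oxazoline) ligand (12 mol %, the enantiomer that gives the S carbinol), Mn powder, Me3SiCl, THF, rt; then 0.5 M HCl, THF, 0 °C to rt
Reagents that add atoms: none
Why: Catalytic asymmetric Nozaki–Hiyama–Kishi 2-(alkoxycarbonyl)allylation, in which the allylchromium species adds to the aldehyde through a closed transition state inside the chiral ligand sphere and so sets the S carbinol centre; the O-silylated hydroxy ester is desilylated and lactonises on mild acidic work-up.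

Step 2
Reactants: 5 (S)-5-(3,4-dimethoxyphenyl)-3-methylenedihydrofuran-2(3H)-one
Product: 7 (S)-5-(3,4-dimethoxyphenyl)-3-hydroxyfuran-2(5H)-one, via diol 6 (not isolated)
Conditions: OsO4 (2 mol %), NaIO4 (3 equiv), 2,6-lutidine (2 equiv), dioxane/H2O 3:1, rt
Reagents that add atoms: osmium tetroxide O=[Os](=O)(=O)=O; sodium periodate [Na+].[O-]I(=O)(=O)=O
Why: Lemieux–Johnson oxidative cleavage (osmylation of the 1,1-disubstituted alkene, then periodate glycol cleavage) removes the exocyclic CH2, and the resulting α-keto lactone should rest as its conjugated enol; C5 is not touched and the electron-rich arene is spared, which ozone might not do.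

Step 3
Reactants: 7 (S)-5-(3,4-dimethoxyphenyl)-3-hydroxyfuran-2(5H)-one
Product: 8 (S)-5-(3,4-dimethoxyphenyl)-2-oxo-2,5-dihydrofuran-3-yl pivalate
Conditions: PivCl (1.2 equiv), pyridine (1.5 equiv), CH2Cl2, −20 to 0 °C
Reagents that add atoms: pivaloyl chloride CC(C)(C)C(Cl)=O
Why: O-acylation of the acidic enol (isotetronic acid type) gives the captodative enol ester; the weak base and low temperature are chosen so that the benzylic C5–H is not removed and the S centre is kept.

Step 4
Reactants: 1 3,4-dimethoxybenzaldehyde; 9 (trimethylsilyl)methanol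
Product: 10 4-{bis[(trimethylsilyl)methoxy]methyl}-1,2-dimethoxybenzene
Conditions: 9 (2.5 equiv), PPTS (5 mol %), cyclohexane, reflux, azeotropic removal of water
Reagents that add atoms: none
Why: Acid-catalysed acetalisation driven by water removal gives a storable precursor of the ylide; no stereocentre is formed.

Step 5
Reactants: 8 (S)-5-(3,4-dimethoxyphenyl)-2-oxo-2,5-dihydrofuran-3-yl pivalate; 10 4-{bis[(trimethylsilyl)methoxy]methyl}-1,2-dimethoxybenzene
Product: 13 (3S,3aR,6S,6aR)-3,6-bis(3,4-dimethoxyphenyl)-1-oxotetrahydro-1H,3H-furo[3,4-c]furan-6a(6H)-yl pivalate (cis-fused lactone; C3 aryl exo; C6 aryl endo), via chloro ether 11 (not isolated), via carbonyl ylide 12 (not isolated)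
Conditions: 10 (3 equiv), AcCl (3 equiv), CH2Cl2, 0 °C to rt, then concentrate; crude 11 in MeCN added over 4 h to 8 and anhydrous CsF (6 equiv), MeCN, rt
Reagents that add atoms: none
Why: Acetyl chloride converts acetal 10 into α-chloro ether 11, which ionises to the aryl-stabilised oxocarbenium ion, and fluoride then removes the silyl group in a silicon-based 1,3-elimination to give the non-stabilised E carbonyl ylide 12, which is trapped by the electron-poor enol-ester C=C of 8. The closest known reaction type is the [3+2] cycloaddition of non-stabilised carbonyl ylides, generated from α-chloroalkyl (trimethylsilyl)methyl ethers and CsF, with acrylates, maleates and other activated alkenes. Ring B is closed by a concerted but asynchronous, suprafacial 1,3-dipolar cycloaddition (4π + 2π) in which the nucleophilic CH2 terminus bonds to the lactone β-carbon (C6a of the target) and the electrophilic aryl-bearing terminus to the α-carbon (C3a of the target), the sense expected from the polarisation of both partners. C6a and C3a are formed cis because the cyclic Z-alkene adds suprafacially, and their absolute configuration is fixed by the C5 aryl group of 8, the ylide approaching the face anti to it. The aryl-bearing ylide carbon (C4 of the target) is set by an endo transition state of the E-ylide, which places the aryl group over the flat lactone carbonyl and away from the pivaloyloxy group, so that the aryl group ends up cis to the lactone carbon and trans to the acyloxy oxygen. The step therefore needs regio-, facial and endo selectivity, which the captodative polarisation of the butenolide, its 5-aryl substituent and the bulk of the pivalate are meant to secure in that order.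

Step 6
Reactants: 13 (3S,3aR,6S,6aR)-3,6-bis(3,4-dimethoxyphenyl)-1-oxotetrahydro-1H,3H-furo[3,4-c]furan-6a(6H)-yl pivalate
Product: 14 (2S,3S,4R)-2-(3,4-dimethoxyphenyl)-4-[(S)-(3,4-dimethoxyphenyl)(hydroxy)methyl]-3-(hydroxymethyl)tetrahydrofuran-3-ol
Conditions: LiAlH4 (5 equiv), THF, 0 °C to reflux; Na2SO4·10H2O quench
Reagents that add atoms: none
Why: Hydride reduction opens the lactone to the primary/benzylic diol and cleaves the pivalate in the same operation; no C–O bond at a stereocentre is broken, so all four centres are retained.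

Step 7
Reactants: 14 (2S,3S,4R)-2-(3,4-dimethoxyphenyl)-4-[(S)-(3,4-dimethoxyphenyl)(hydroxy)methyl]-3-(hydroxymethyl)tetrahydrofuran-3-ol
Product: 16 (3aS,4S,6aS)-1,4-bis(3,4-dimethoxyphenyl)tetrahydro-1H,3H-furo[3,4-c]furan-1,3a(4H)-diol (C1 hemiketal; anomer mixture), via keto diol 15 (not isolated)
Conditions: activated MnO2 (20 equiv), CH2Cl2, rt
Reagents that add atoms: none
Why: MnO2 should oxidise only the benzylic secondary alcohol (not the primary or tertiary alcohol, nor the benzylic ether C–H), which deliberately erases the relay stereocentre; the keto diol closes through its primary hydroxyl to the five-membered hemiketal, which also shields the β-hydroxy ketone from retro-aldol cleavage.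

Step 8
Reactants: 16 (3aS,4S,6aS)-1,4-bis(3,4-dimethoxyphenyl)tetrahydro-1H,3H-furo[3,4-c]furan-1,3a(4H)-diol
Product: 18 (1R,3aS,4S,6aR)-1,4-bis(3,4-dimethoxyphenyl)tetrahydro-1H,3H-furo[3,4-c]furan-3a(4H)-ol, via oxocarbenium ion 17 (not isolated)
Conditions: Et3SiH (5 equiv), BF3·OEt2 (2 equiv), CH2Cl2, −78 °C; sat. aq. NaHCO3 quench
Reagents that add atoms: none
Why: Ionic hydrogenation of a cyclic hemiketal through the aryl-stabilised oxocarbenium ion, in which hydride is delivered to the convex face of the cis-fused bicycle (the concave face is further blocked by the endo aryl group of ring B), so the new C1–H is exo and the C1 aryl group endo (1R); the low temperature is meant to leave the second benzylic C–O bond intact.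

## Compound list

1 | 3,4-dimethoxybenzaldehyde (veratraldehyde) | COc1ccc(C=O)cc1OC | starting material
2 | ethyl 2-(bromomethyl)acrylate | C=C(CBr)C(=O)OCC | starting material
3 | ethyl (S)-4-(3,4-dimethoxyphenyl)-2-methylene-4-(trimethylsilyloxy)butanoate | C=C(C[C@H](O[Si](C)(C)C)c1ccc(OC)c(OC)c1)C(=O)OCC | intermediate
4 | ethyl (S)-4-(3,4-dimethoxyphenyl)-4-hydroxy-2-methylenebutanoate | C=C(C[C@H](O)c1ccc(OC)c(OC)c1)C(=O)OCC | intermediate
5 | (S)-5-(3,4-dimethoxyphenyl)-3-methylenedihydrofuran-2(3H)-one | C=C1C[C@@H](c2ccc(OC)c(OC)c2)OC1=O | intermediate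
6 | (5S)-5-(3,4-dimethoxyphenyl)-3-hydroxy-3-(hydroxymethyl)dihydrofuran-2(3H)-one (C3 epimers) | OCC1(O)C[C@@H](c2ccc(OC)c(OC)c2)OC1=O | intermediate
7 | (S)-5-(3,4-dimethoxyphenyl)-3-hydroxyfuran-2(5H)-one (enol of the 2,3-dione) | OC1=C[C@@H](c2ccc(OC)c(OC)c2)OC1=O | intermediate
8 | (S)-5-(3,4-dimethoxyphenyl)-2-oxo-2,5-dihydrofuran-3-yl pivalate | CC(C)(C)C(=O)OC1=C[C@@H](c2ccc(OC)c(OC)c2)OC1=O | intermediate
9 | (trimethylsilyl)methanol | C[Si](C)(C)CO | starting material
10 | 4-{bis[(trimethylsilyl)methoxy]methyl}-1,2-dimethoxybenzene | COc1ccc(C(OC[Si](C)(C)C)OC[Si](C)(C)C)cc1OC | intermediate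
11 | 4-{chloro[(trimethylsilyl)methoxy]methyl}-1,2-dimethoxybenzene (racemic) | COc1ccc(C(Cl)OC[Si](C)(C)C)cc1OC | intermediate
12 | (E)-carbonyl ylide, veratraldehyde O-methylide (ArCH=O(+)–CH2(−)) | COc1ccc(/C=[O+]/[CH2-])cc1OC | intermediate
13 | (3S,3aR,6S,6aR)-3,6-bis(3,4-dimethoxyphenyl)-1-oxotetrahydro-1H,3H-furo[3,4-c]furan-6a(6H)-yl pivalate | COc1ccc([C@H]2OC(=O)[C@@]3(OC(=O)C(C)(C)C)[C@@H]2CO[C@H]3c2ccc(OC)c(OC)c2)cc1OC | intermediate
14 | (2S,3S,4R)-2-(3,4-dimethoxyphenyl)-4-[(S)-(3,4-dimethoxyphenyl)(hydroxy)methyl]-3-(hydroxymethyl)tetrahydrofuran-3-ol | COc1ccc([C@@H](O)[C@H]2CO[C@@H](c3ccc(OC)c(OC)c3)[C@@]2(O)CO)cc1OC | intermediate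
15 | (3,4-dimethoxyphenyl)[(3S,4S,5S)-5-(3,4-dimethoxyphenyl)-4-hydroxy-4-(hydroxymethyl)tetrahydrofuran-3-yl]methanone | COc1ccc(C(=O)[C@H]2CO[C@@H](c3ccc(OC)c(OC)c3)[C@@]2(O)CO)cc1OC | intermediate
16 | (3aS,4S,6aS)-1,4-bis(3,4-dimethoxyphenyl)tetrahydro-1H,3H-furo[3,4-c]furan-1,3a(4H)-diol (C1 hemiketal, anomer mixture) | COc1ccc(C2(O)OC[C@@]3(O)[C@@H]2CO[C@H]3c2ccc(OC)c(OC)c2)cc1OC | intermediate
17 | cyclic C1 oxocarbenium ion derived from 16 | COc1ccc(C2=[O+]C[C@@]3(O)[C@@H]2CO[C@H]3c2ccc(OC)c(OC)c2)cc1OC | intermediate
18 | (1R,3aS,4S,6aR)-1,4-bis(3,4-dimethoxyphenyl)tetrahydro-1H,3H-furo[3,4-c]furan-3a(4H)-ol | COc1ccc([C@@H]2OC[C@@]3(O)[C@@H]2CO[C@H]3c2ccc(OC)c(OC)c2)cc1OC | target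

## Step count and risks

Total step count: 8. Longest linear sequence: 7 (steps 1, 2, 3, 5, 6, 7, 8); step 4 is a one-step branch.

Steps most likely to fail:

**Step 5 (key step).** The ylide aryl group may not adopt the endo position, so that it ends up exo, cis to the acyloxy group, on ring B; fluoride may also erode the configuration of 8 at its acidic C5–H before trapping.

**Step 8.** The Lewis acid may ionise the second benzylic C–O bond (C4–O5), which would epimerise the ring B aryl group to the exo position or lead to over-reduction; hydride delivery may also not be fully convex-face selective. The fallback sets out from 16 and comes back at 18, and avoids the Lewis acid altogether. Asymmetric transfer hydrogenation of the open ketone form of 16 with RuCl(p-cymene)[(R,R)-TsDPEN] in HCO2H/Et3N should give, under reagent control, the benzylic R carbinol, (2S,3S,4R)-2-(3,4-dimethoxyphenyl)-4-[(R)-(3,4-dimethoxyphenyl)(hydroxy)methyl]-3-(hydroxymethyl)tetrahydrofuran-3-ol F1. Primary-selective sulfonylation (TsCl, Et3N, cat. Bu2SnO, CH2Cl2) gives the primary tosylate F2. Warming F2 in pyridine should close ring A by attack of the neutral benzylic hydroxyl on the CH2–OTs carbon (5-exo-tet), with retention at the benzylic carbon, to give 18.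

**Step 1.** The chromium-catalysed allylation of the electron-rich aldehyde may turn over slowly, so that a racemic background addition erodes the enantiomeric purity on which every later centre depends. The fallback sets out from 1 and 2 and comes back at 4, and sets the centre by reagent-controlled ketone reduction instead. Barbier allylation (Zn dust, sat. aq. NH4Cl/THF) gives racemic ethyl 4-(3,4-dimethoxyphenyl)-4-hydroxy-2-methylenebutanoate F3. MnO2 oxidises it to ethyl 4-(3,4-dimethoxyphenyl)-2-methylene-4-oxobutanoate F4. Corey–Bakshi–Shibata reduction ((R)-2-methyl-CBS-oxazaborolidine, catecholborane, toluene, −78 °C; aryl as the large group) should give the S alcohol 4, which lactonises to 5 with PPTS.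

## Further compounds

F1 | step 8 | (2S,3S,4R)-2-(3,4-dimethoxyphenyl)-4-[(R)-(3,4-dimethoxyphenyl)(hydroxy)methyl]-3-(hydroxymethyl)tetrahydrofuran-3-ol | COc1ccc([C@H](O)[C@H]2CO[C@@H](c3ccc(OC)c(OC)c3)[C@@]2(O)CO)cc1OC
F2 | step 8 | primary 4-methylbenzenesulfonate of F1 (tosyl on the CH2OH group at C3 of the tetrahydrofuran) | COc1ccc([C@H](O)[C@H]2CO[C@@H](c3ccc(OC)c(OC)c3)[C@@]2(O)COS(=O)(=O)c2ccc(C)cc2)cc1OC
F3 | step 1 | racemic ethyl 4-(3,4-dimethoxyphenyl)-4-hydroxy-2-methylenebutanoate | C=C(CC(O)c1ccc(OC)c(OC)c1)C(=O)OCC
F4 | step 1 | ethyl 4-(3,4-dimethoxyphenyl)-2-methylene-4-oxobutanoate | C=C(CC(=O)c1ccc(OC)c(OC)c1)C(=O)OCC
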